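The easy mistake with these runs was to read the split between target and intermediate B as a race, with second reagent as the handle on it. I tested that on the readings.

all flasks: substrate 0.38 M; partner 0.684 M; third reagent 0.456 M
- Sunday's: second reagent 0.47 M; run made earlier
- Monday's: second reagent 0.46 M; run made earlier
- Friday's: second reagent 0.48 M; run made earlier
- west: second reagent 0.420 M; time 4.0 min
- south-east: second reagent 0.630 M; time 4.0 min

| run | time / s | target / % | intermediate A / % | intermediate B / % | substrate / % |
|---|---|---|---|---|---|
| Sunday's | 25.0 | 8.5 | 31.1 | 10.7 | 49.2 |
| Sunday's | 50.0 | 23.8 | 28.6 | 15.4 | 29.2 |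
| Sunday's | 80.0 | 37.6 | 24.0 | 21.6 | 15.7 |
| Sunday's | 90.0 | 40.7 | 20.7 | 25.5 | 13.5 |
| Sunday's | 120 | 45.2 | 16.4 | 28.9 | 7.0 |
| Monday's | 10.0 | 0.1 | 21.5 | 1.3 | 72.8 |
| Monday's | 20.0 | 6.0 | 29.4 | 9.0 | 57.0 |
| Monday's | 30.0 | 11.7 | 32.0 | 12.4 | 44.4 |
| Monday's | 60.0 | 28.8 | 29.5 | 16.0 | 23.7 |
| Monday's | 120 | 45.3 | 16.3 | 27.5 | 7.6 |
| Friday's | 10.0 | 1.4 | 22.1 | 5.2 | 72.0 |
| Friday's | 20.0 | 6.4 | 31.3 | 9.4 | 54.8 |
| Friday's | 30.0 | 13.4 | 32.4 | 12.9 | 45.7 |
| Friday's | 60.0 | 28.7 | 26.9 | 19.5 | 23.0 |
| Friday's | 120 | 47.1 | 17.5 | 25.5 | 8.2 |

(readings scatter by 1 percentage point)

- the numbers in the tables scatter by 1 percentage point (one standard deviation)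
- a reading or a percentage of target counts all its forms, free or not

- which of these there is most of at the end, counted by the substrate in it, west (target / substrate / intermediate A / intermediate B)
- which of these there is most of at the end, counted by the substrate in it, south-east (target / substrate / intermediate A / intermediate B)
- amount of the one of these that there is most of at the end, in percent of the substrate charged, west
- amount of the one of these that there is most of at the end, in percent of the substrate charged, south-east

I divided the amount of target by the joint amount of target and intermediate B, and followed that share through the runs: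

s = c(target) / (c(target) + c(intermediate B))

Pooled over Monday's and Friday's runs, s read 0.498 at 30.0 s and 0.618 at 60.0 s, so it climbed. Pooled over the three runs at 120 s, the end share (my name for it) read 0.627. In Monday's and Friday's runs both amounts went on growing meanwhile. I read that as an exchange between the two, thermodynamic rather than kinetic control. But the runs span just 0.46 M to 0.48 M of second reagent, so holding s across west and south-east was my assumption. My reckoning was:

target at the end ≈ s × (charge − substrate left − intermediate A left)

I did not reckon the two leftovers, so I took s of the whole charge, 62.7 %, as a ceiling for target in both flasks. I expected south-east nearer to it, with 0.630 M of second reagent against 0.420 M in west. Target had to lead intermediate B in both, because s stood above 0.373.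

The forecast named target for west and target for south-east, at 52 % and 66 %, holding that “Intermediate A forms first, then drains to target and intermediate B”. Its south-east figure stands above my ceiling, and there we differ.

South-east gave 58.3 % of target and west 54.2 %, with target largest in both, so the forecast's south-east figure was 7.7 percentage points too high. Left until 40.0 min, west held 60.2 % of target and south-east 60.2 %. Put to use on south-east, s with the 1.49 % of substrate and 2.36 % of intermediate A left gives 60.3 %.

    partner → decomposition product (k = 2.50 × 10⁻⁶ s⁻¹)
    second reagent + intermediate A → intermediate B (k = 0.0800 M⁻¹ s⁻¹)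
    third reagent + intermediate B ⇌ target (K = 6.10 M⁻¹, k = 0.210 M⁻¹ s⁻¹)
    substrate + partner → intermediate A (k = 0.0490 M⁻¹ s⁻¹)
    partner + target ⇌ idle adduct, settled at all times (K = 0.320 M⁻¹)

The neighbour with 0.27 M of partner kept 36 % of substrate and 1.98 % of intermediate A, so s gives 38.9 % of target there. The computed flask gives 39.9 %.

Readings and results are calculated on assumed constants; the scatter is artificial.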